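**Retrosynthetic overview**

1. The target is read as epicatechin 3-O-gallate-(4β→8)-epicatechin 3-O-gallate-(4β→6)-catechin (24); the last step is global hydrogenolysis of the perbenzylated, C8-brominated trimer 23.
2. Enabling feature: C4 of the upper unit is a diarylmethine carbon held between two phloroglucinol-type rings (C4a of its own ring A and C8 of ring A of the middle unit) and flanked by the C3 gallate, so it is an aldehyde carbon that has been arylated twice.
3. Key disconnection: both aryl bonds at this carbon are cut in one retro-bis-arylation, the C4–C4a bond (opening ring C of the upper unit) and the C4–C8 interflavan bond, giving open-chain aldehyde 12 and dimer 20.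
4. Aldehyde 12 comes from 3,4-bis(benzyloxy)benzaldehyde by syn-selective asymmetric alkoxyallylboration (sets C2 and C3), O-arylation, gallate esterification and alkene cleavage; dimer 20 comes from epicatechin (C4-activated gallate 19) and catechin (C8-brominated nucleophile 15) by 4β→6 coupling.
5. Ring order: rings A, B and C of the middle and lower units are taken from the natural flavan-3-ols; ring C of the upper unit is closed last, in the key step, between preformed rings A and B.

Key step: step 12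

Remark: compounds 2, 6, 9 and (−)-Ipc2BOMe are treated as purchasable, and the 3-OH of the lower (catechin) unit is carried unprotected because it is free in the target.

**Route**

Step 1
Reactants: 1 3,4-bis(benzyloxy)benzaldehyde; 2 allyl methoxymethyl ether
Product: 5 (1R,2R)-1-[3,4-bis(benzyloxy)phenyl]-2-(methoxymethoxy)but-3-en-1-ol, via Z-γ-(methoxymethoxy)allyl-diisopinocampheylborane 3 (not isolated), via diisopinocampheylborinate adduct 4 (not isolated)
Conditions: 2, s-BuLi, THF, −78 °C; (−)-Ipc2BOMe, −78 °C; BF3·OEt2; then 1, −78 °C; NaOH, H2O2, 0 °C → rt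
Reagents that add atoms: none
Why: Asymmetric γ-alkoxyallylboration (Brown allylboration): the Z-allylborane 3 adds through a closed chair (Zimmerman–Traxler) transition state that turns the Z geometry into the syn relation of C1–OH and C2–OMOM, while the isopinocampheyl groups derived from (+)-α-pinene direct attack to the Si face of the aldehyde, so both stereocentres of the upper unit (future C2 and C3) should be set as (1R,2R) after oxidative release from 4.

Step 2
Reactants: 5 (1R,2R)-1-[3,4-bis(benzyloxy)phenyl]-2-(methoxymethoxy)but-3-en-1-ol; 6 1,3-bis(benzyloxy)-5-bromobenzene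
Product: 7 4-[(1R,2R)-1-[3,5-bis(benzyloxy)phenoxy]-2-(methoxymethoxy)but-3-en-1-yl]-1,2-bis(benzyloxy)benzene
Conditions: [Pd(allyl)Cl]2 (2.5 mol %), RockPhos (6 mol %), Cs2CO3, toluene, 90 °C; 6 in 1.5-fold excess
Reagents that add atoms: none
Why: Palladium-catalysed C–O cross-coupling of a secondary alcohol with an aryl bromide (Buchwald–Hartwig etherification): the bulky biarylphosphine favours C–O reductive elimination over β-hydride elimination, and because the carbinol C–O bond is never broken C1 should keep its R configuration.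

Step 3
Reactants: 7 4-[(1R,2R)-1-[3,5-bis(benzyloxy)phenoxy]-2-(methoxymethoxy)but-3-en-1-yl]-1,2-bis(benzyloxy)benzene
Product: 8 (1R,2R)-1-[3,4-bis(benzyloxy)phenyl]-1-[3,5-bis(benzyloxy)phenoxy]but-3-en-2-ol
Conditions: TMSOTf, 2,2'-bipyridyl, CH2Cl2, 0 °C; then H2O, rt
Reagents that add atoms: none
Why: Chemoselective acetal cleavage: TMSOTf with 2,2'-bipyridyl converts the aliphatic MOM ether into a bipyridinium N,O-acetal salt that water hydrolyses to the alcohol, a buffered procedure that should leave the benzyl ethers, the alkene and the ionisable benzylic aryl ether untouched and involves neither stereocentre.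

Step 4
Reactants: 8 (1R,2R)-1-[3,4-bis(benzyloxy)phenyl]-1-[3,5-bis(benzyloxy)phenoxy]but-3-en-2-ol; 9 3,4,5-tris(benzyloxy)benzoic acid
Product: 10 (1R,2R)-1-[3,4-bis(benzyloxy)phenyl]-1-[3,5-bis(benzyloxy)phenoxy]but-3-en-2-yl 3,4,5-tris(benzyloxy)benzoate
Conditions: DCC, DMAP (cat.), CH2Cl2, 0 °C → rt
Reagents that add atoms: none
Why: Steglich esterification acylates the only free hydroxyl at oxygen, so C2 is retained, and installs the gallate that later directs the C4 configuration.

Step 5
Reactants: 10 (1R,2R)-1-[3,4-bis(benzyloxy)phenyl]-1-[3,5-bis(benzyloxy)phenoxy]but-3-en-2-yl 3,4,5-tris(benzyloxy)benzoate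
Product: 12 (1R,2S)-1-[3,4-bis(benzyloxy)phenyl]-1-[3,5-bis(benzyloxy)phenoxy]-3-oxopropan-2-yl 3,4,5-tris(benzyloxy)benzoate, via vicinal diol 11 (not isolated)
Conditions: OsO4 (2 mol %), NaIO4, 2,6-lutidine, 1,4-dioxane/H2O, rt; crude aldehyde dried and used at once
Reagents that add atoms: sodium periodate, [Na+].[O-]I(=O)(=O)=O
Why: Lemieux–Johnson oxidation: catalytic OsO4 (reoxidised by periodate, which thereby supplies the oxygen) dihydroxylates the only alkene to 11 and NaIO4 cleaves it directly to the aldehyde, the electron-rich arenes being inert to both oxidants; the stereocentres are not touched (the descriptor at C2 changes to S only because the CHO group outranks the neighbouring carbon).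

Step 6
Reactants: 13 (+)-catechin
Product: 14 5,7,3',4'-tetra-O-benzyl-(+)-catechin
Conditions: BnBr, K2CO3, DMF, 0 °C → rt
Reagents that add atoms: benzyl bromide, BrCc1ccccc1
Why: Williamson ether synthesis: K2CO3 deprotonates only the four phenols, so benzylation should stop at the tetra-ether with the secondary 3-OH and both stereocentres unchanged.

Step 7
Reactants: 14 5,7,3',4'-tetra-O-benzyl-(+)-catechin
Product: 15 8-bromo-5,7,3',4'-tetra-O-benzyl-(+)-catechin
Conditions: NBS (1.0 equiv), CH2Cl2, −78 °C → rt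
Reagents that add atoms: N-bromosuccinimide, O=C1CCC(=O)N1Br
Why: Electrophilic aromatic bromination with NBS occurs on the phloroglucinol-type ring A at C8, the more reactive of its two free positions, giving a cap that blocks C8 in both later couplings and is removed in the last step.

Step 8
Reactants: 16 (−)-epicatechin
Product: 17 5,7,3',4'-tetra-O-benzyl-(−)-epicatechin
Conditions: BnBr, K2CO3, DMF, 0 °C → rt
Reagents that add atoms: benzyl bromide, BrCc1ccccc1
Why: Williamson ether synthesis as in step 6, leaving the axial 3-OH free and the stereocentres unchanged.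

Step 9
Reactants: 17 5,7,3',4'-tetra-O-benzyl-(−)-epicatechin
Product: 18 4β-(2-ethoxyethoxy)-5,7,3',4'-tetra-O-benzyl-(−)-epicatechin
Conditions: DDQ, 2-ethoxyethanol, CH2Cl2, rt
Reagents that add atoms: 2-ethoxyethanol, CCOCCO
Why: DDQ benzylic oxidation: hydride abstraction from C4, assisted by the oxygen donors of ring A, gives a quinone-methide-type cation that 2-ethoxyethanol traps on the β face, anti to the 2-aryl and 3-hydroxyl groups, giving a latent C4 cation.

Step 10
Reactants: 18 4β-(2-ethoxyethoxy)-5,7,3',4'-tetra-O-benzyl-(−)-epicatechin; 9 3,4,5-tris(benzyloxy)benzoic acid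
Product: 19 4β-(2-ethoxyethoxy)-5,7,3',4'-tetra-O-benzyl-(−)-epicatechin 3-O-[3,4,5-tris(benzyloxy)benzoate]
Conditions: DCC, DMAP, CH2Cl2, rt
Reagents that add atoms: none
Why: Steglich esterification of the hindered axial 3-OH takes place at oxygen, so no stereocentre is affected, and the ester serves as participating group in step 11.

Step 11
Reactants: 19 4β-(2-ethoxyethoxy)-5,7,3',4'-tetra-O-benzyl-(−)-epicatechin 3-O-[3,4,5-tris(benzyloxy)benzoate]; 15 8-bromo-5,7,3',4'-tetra-O-benzyl-(+)-catechin
Product: 20 [5,7,3',4'-tetra-O-benzylepicatechin 3-O-(tri-O-benzylgallate)]-(4β→6)-[8-bromo-5,7,3',4'-tetra-O-benzylcatechin]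
Conditions: TMSOTf (cat.), CH2Cl2, −78 °C; 15 in 4-fold excess; Et3N quench
Reagents that add atoms: none
Why: Lewis-acid-promoted Friedel–Crafts interflavan coupling: TMSOTf ionises the 4-alkoxy group of 19, the C4 cation is shielded on the α face by the participating 3-O-acyl group, and C6 of 15 (its only free ring-A position, C8 being brominated) attacks from the β face to set the 4β (3,4-trans) configuration of the middle unit, the excess of 15 suppressing self-condensation of 19 through its own C8.

Step 12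
Reactants: 12 (1R,2S)-1-[3,4-bis(benzyloxy)phenyl]-1-[3,5-bis(benzyloxy)phenoxy]-3-oxopropan-2-yl 3,4,5-tris(benzyloxy)benzoate; 20 [5,7,3',4'-tetra-O-benzylepicatechin 3-O-(tri-O-benzylgallate)]-(4β→6)-[8-bromo-5,7,3',4'-tetra-O-benzylcatechin]
Product: 23 [5,7,3',4'-tetra-O-benzylepicatechin 3-O-(tri-O-benzylgallate)]-(4β→8)-[5,7,3',4'-tetra-O-benzylepicatechin 3-O-(tri-O-benzylgallate)]-(4β→6)-[8-bromo-5,7,3',4'-tetra-O-benzylcatechin], via flavan-4-ol 21 (not isolated), via bridged acyloxonium triflate 22 (not isolated)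
Conditions: TMSOTf (0.3 equiv), 4 Å molecular sieves, CH2Cl2, −78 → −30 °C; 12 added over 1 h to 20 (2 equiv); Et3N quench
Reagents that add atoms: none
Why: Proposed new method: TMSOTf activates the aldehyde carbon of 12 (the future C4) and one of the two equivalent ortho carbons of the symmetric 3,5-dibenzyloxyphenoxy ring attacks it (intramolecular Friedel–Crafts hydroxyalkylation), forming the C4–C4a bond and closing ring C of the upper unit to give flavan-4-ol 21 as a mixture of C4 epimers; acid then ionises either epimer to one ring-A-stabilised C4 cation, which the 3-O-galloyl carbonyl captures on the α face as the cis-fused acyloxonium ion 22, and C8 of the middle unit of 20 opens this ion from the β face (intermolecular Friedel–Crafts alkylation) to give 23. The closest known reaction types are the acid-catalysed cyclisation of 3-aryloxypropanals to chroman-4-ols, the bis-arylation of aldehydes by electron-rich arenes (Baeyer-type condensation, known in tandem form for 9-arylxanthenes from 2-aryloxybenzaldehydes) and the TMSOTf-mediated coupling of 4-alkoxy- or 4-hydroxyflavan-3-ol derivatives with flavan nucleophiles; what has not been shown is both arylations on the aldehyde carbon of an open-chain α-acyloxy-β-aryloxy aldehyde in one flask. The ring closure is six-membered and exo-trig at the carbonyl carbon (the C=O bond stays outside the new ring) with the attacking arene C=C bond inside it (endo), an unstrained chroman closure. C4 is the only new stereocentre and the step is stereoconvergent: both epimers of 21 pass through 22, whose anti opening (neighbouring-group participation by the C3 ester, reinforced by the known preference of 2,3-cis flavan-4-yl cations for attack trans to the 3-substituent) should give the 3,4-trans (4β, 4R) configuration; should 20 add to the aldehyde before the ring closes, the diarylcarbinol ionises to the analogous cation stabilised by ring A of the middle unit, and ring closure through C4–C4a, again anti to the participating ester, leads to the same product. The selectivities needed are (a) C8 over C6 of the middle unit, secured by the higher nucleophilicity and lower hindrance of C8 in 5,7-di-O-benzylflavans and by the bromine that blocks C8 of the lower unit, (b) cross-coupling over self-condensation through the free C6/C8 positions of the new upper ring A, secured by slow addition of 12 to excess 20, (c) chroman over indane closure, secured by the far higher nucleophilicity of the phloroglucinol-type ring compared with the catechol-type ring B, and (d) integrity of C3, secured by the non-basic medium and low temperature.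

Step 13
Reactants: 23 [5,7,3',4'-tetra-O-benzylepicatechin 3-O-(tri-O-benzylgallate)]-(4β→8)-[5,7,3',4'-tetra-O-benzylepicatechin 3-O-(tri-O-benzylgallate)]-(4β→6)-[8-bromo-5,7,3',4'-tetra-O-benzylcatechin]
Product: 24 epicatechin 3-O-gallate-(4β→8)-epicatechin 3-O-gallate-(4β→6)-catechin (CNP0154615.1)
Conditions: H2 (1 atm), Pd(OH)2/C, Et3N (1.2 equiv), THF/MeOH/H2O, rt
Reagents that add atoms: none
Why: Catalytic hydrogenolysis over Pd(OH)2/C should remove all eighteen benzyl ethers and hydrodebrominate C8 of the lower unit in one operation, Et3N neutralising the HBr so that the acid-labile interflavan bonds, the two gallate esters and all eight stereocentres are preserved.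

**Compound list**

1 | 3,4-bis(benzyloxy)benzaldehyde | O=Cc1ccc(OCc2ccccc2)c(OCc2ccccc2)c1 | starting material
2 | allyl methoxymethyl ether [3-(methoxymethoxy)prop-1-ene] | C=CCOCOC | starting material
3 | [(Z)-3-(methoxymethoxy)prop-2-en-1-yl]diisopinocampheylborane (Ipc groups from (+)-α-pinene) | COCO/C=C\CB([C@@H]1C[C@@H]2C[C@H]([C@H]1C)C2(C)C)[C@@H]1C[C@@H]2C[C@H]([C@H]1C)C2(C)C | intermediate (not isolated)
4 | diisopinocampheylborinate ester of 5 | COCO[C@H](C=C)[C@H](OB([C@@H]1C[C@@H]2C[C@H]([C@H]1C)C2(C)C)[C@@H]1C[C@@H]2C[C@H]([C@H]1C)C2(C)C)c1ccc(OCc2ccccc2)c(OCc2ccccc2)c1 | intermediate (not isolated)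
5 | (1R,2R)-1-[3,4-bis(benzyloxy)phenyl]-2-(methoxymethoxy)but-3-en-1-ol | COCO[C@H](C=C)[C@H](O)c1ccc(OCc2ccccc2)c(OCc2ccccc2)c1 | intermediate
6 | 1,3-bis(benzyloxy)-5-bromobenzene | Brc1cc(OCc2ccccc2)cc(OCc2ccccc2)c1 | starting material
7 | 4-[(1R,2R)-1-[3,5-bis(benzyloxy)phenoxy]-2-(methoxymethoxy)but-3-en-1-yl]-1,2-bis(benzyloxy)benzene | COCO[C@H](C=C)[C@H](Oc1cc(OCc2ccccc2)cc(OCc2ccccc2)c1)c1ccc(OCc2ccccc2)c(OCc2ccccc2)c1 | intermediate
8 | (1R,2R)-1-[3,4-bis(benzyloxy)phenyl]-1-[3,5-bis(benzyloxy)phenoxy]but-3-en-2-ol | O[C@H](C=C)[C@H](Oc1cc(OCc2ccccc2)cc(OCc2ccccc2)c1)c1ccc(OCc2ccccc2)c(OCc2ccccc2)c1 | intermediate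
9 | 3,4,5-tris(benzyloxy)benzoic acid | OC(=O)c1cc(OCc2ccccc2)c(OCc2ccccc2)c(OCc2ccccc2)c1 | starting material
10 | (1R,2R)-1-[3,4-bis(benzyloxy)phenyl]-1-[3,5-bis(benzyloxy)phenoxy]but-3-en-2-yl 3,4,5-tris(benzyloxy)benzoate | O=C(O[C@H](C=C)[C@H](Oc1cc(OCc2ccccc2)cc(OCc2ccccc2)c1)c1ccc(OCc2ccccc2)c(OCc2ccccc2)c1)c1cc(OCc2ccccc2)c(OCc2ccccc2)c(OCc2ccccc2)c1 | intermediate
11 | 3,4-diol of 10 (both C3 epimers) | O=C(O[C@H](C(O)CO)[C@H](Oc1cc(OCc2ccccc2)cc(OCc2ccccc2)c1)c1ccc(OCc2ccccc2)c(OCc2ccccc2)c1)c1cc(OCc2ccccc2)c(OCc2ccccc2)c(OCc2ccccc2)c1 | intermediate (not isolated)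
12 | (1R,2S)-1-[3,4-bis(benzyloxy)phenyl]-1-[3,5-bis(benzyloxy)phenoxy]-3-oxopropan-2-yl 3,4,5-tris(benzyloxy)benzoate | O=C(O[C@H](C=O)[C@H](Oc1cc(OCc2ccccc2)cc(OCc2ccccc2)c1)c1ccc(OCc2ccccc2)c(OCc2ccccc2)c1)c1cc(OCc2ccccc2)c(OCc2ccccc2)c(OCc2ccccc2)c1 | intermediate
13 | (+)-catechin | O[C@H]1Cc2c(O)cc(O)cc2O[C@@H]1c1ccc(O)c(O)c1 | starting material
14 | 5,7,3',4'-tetra-O-benzyl-(+)-catechin | O[C@H]1Cc2c(OCc3ccccc3)cc(OCc3ccccc3)cc2O[C@@H]1c1ccc(OCc2ccccc2)c(OCc2ccccc2)c1 | intermediate
15 | 8-bromo-5,7,3',4'-tetra-O-benzyl-(+)-catechin | O[C@H]1Cc2c(OCc3ccccc3)cc(OCc3ccccc3)c(Br)c2O[C@@H]1c1ccc(OCc2ccccc2)c(OCc2ccccc2)c1 | intermediate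
16 | (−)-epicatechin | O[C@@H]1Cc2c(O)cc(O)cc2O[C@@H]1c1ccc(O)c(O)c1 | starting material
17 | 5,7,3',4'-tetra-O-benzyl-(−)-epicatechin | O[C@@H]1Cc2c(OCc3ccccc3)cc(OCc3ccccc3)cc2O[C@@H]1c1ccc(OCc2ccccc2)c(OCc2ccccc2)c1 | intermediate
18 | 4β-(2-ethoxyethoxy)-5,7,3',4'-tetra-O-benzyl-(−)-epicatechin | O[C@@H]1[C@@H](OCCOCC)c2c(OCc3ccccc3)cc(OCc3ccccc3)cc2O[C@@H]1c1ccc(OCc2ccccc2)c(OCc2ccccc2)c1 | intermediate
19 | 4β-(2-ethoxyethoxy)-5,7,3',4'-tetra-O-benzyl-(−)-epicatechin 3-O-[3,4,5-tris(benzyloxy)benzoate] | O=C(O[C@@H]1[C@@H](OCCOCC)c2c(OCc3ccccc3)cc(OCc3ccccc3)cc2O[C@@H]1c1ccc(OCc2ccccc2)c(OCc2ccccc2)c1)c1cc(OCc2ccccc2)c(OCc2ccccc2)c(OCc2ccccc2)c1 | intermediate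
20 | [5,7,3',4'-tetra-O-benzylepicatechin 3-O-(tri-O-benzylgallate)]-(4β→6)-[8-bromo-5,7,3',4'-tetra-O-benzylcatechin] | c1c(OCc3ccccc3)cc(OCc3ccccc3)c2c1O[C@H](c1ccc(OCc3ccccc3)c(OCc3ccccc3)c1)[C@H](OC(=O)c1cc(OCc3ccccc3)c(OCc3ccccc3)c(OCc3ccccc3)c1)[C@H]2c1c(OCc3ccccc3)c(Br)c2c(c1OCc1ccccc1)C[C@H](O)[C@@H](c1ccc(OCc3ccccc3)c(OCc3ccccc3)c1)O2 | intermediate
21 | 4-hydroxy-5,7,3',4'-tetra-O-benzylepicatechin 3-O-(tri-O-benzylgallate) (both C4 epimers) | O=C(O[C@@H]1C(O)c2c(OCc3ccccc3)cc(OCc3ccccc3)cc2O[C@@H]1c1ccc(OCc2ccccc2)c(OCc2ccccc2)c1)c1cc(OCc2ccccc2)c(OCc2ccccc2)c(OCc2ccccc2)c1 | intermediate (not isolated)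
22 | 3,4-cis-fused 2-aryl-1,3-dioxolan-2-ylium triflate of the upper unit (C4–O on the α face) | [O-]S(=O)(=O)C(F)(F)F.O1[C@@H]2[C@H]([O+]=C1c1cc(OCc3ccccc3)c(OCc3ccccc3)c(OCc3ccccc3)c1)c1c(OCc3ccccc3)cc(OCc3ccccc3)cc1O[C@@H]2c1ccc(OCc3ccccc3)c(OCc3ccccc3)c1 | intermediate (not isolated)
23 | [5,7,3',4'-tetra-O-benzylepicatechin 3-O-(tri-O-benzylgallate)]-(4β→8)-[5,7,3',4'-tetra-O-benzylepicatechin 3-O-(tri-O-benzylgallate)]-(4β→6)-[8-bromo-5,7,3',4'-tetra-O-benzylcatechin] | O=C(O[C@@H]1[C@@H](c2c(OCc4ccccc4)cc(OCc4ccccc4)c3c2O[C@H](c2ccc(OCc4ccccc4)c(OCc4ccccc4)c2)[C@H](OC(=O)c2cc(OCc4ccccc4)c(OCc4ccccc4)c(OCc4ccccc4)c2)[C@H]3c2c(OCc4ccccc4)c(Br)c3c(c2OCc4ccccc4)C[C@H](O)[C@@H](c2ccc(OCc4ccccc4)c(OCc4ccccc4)c2)O3)c2c(OCc4ccccc4)cc(OCc4ccccc4)cc2O[C@@H]1c1ccc(OCc4ccccc4)c(OCc4ccccc4)c1)c1cc(OCc4ccccc4)c(OCc4ccccc4)c(OCc4ccccc4)c1 | intermediate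
24 | epicatechin 3-O-gallate-(4β→8)-epicatechin 3-O-gallate-(4β→6)-catechin (CNP0154615.1) | O=C(O[C@@H]1[C@@H](c2c(O)cc(O)c3c2O[C@H](c2ccc(O)c(O)c2)[C@H](OC(=O)c2cc(O)c(O)c(O)c2)[C@H]3c2c(O)cc3c(c2O)C[C@H](O)[C@@H](c2ccc(O)c(O)c2)O3)c2c(O)cc(O)cc2O[C@@H]1c1ccc(O)c(O)c1)c1cc(O)c(O)c(O)c1 | target

**Step count and risks**

Total step count: 13. Longest linear sequence: 7 steps (steps 1, 2, 3, 4, 5, 12, 13).

Steps most likely to fail:

1. Step 12 (Proposed new method). What may go wrong: oligomerisation through the free C6/C8 positions of the upper ring A once ring C has closed, attack at C6 instead of C8 of the middle unit, or epimerisation and β-elimination of the aldehyde before it cyclises. Fallback with known chemistry: set out from 19 and 20 and couple them directly (TMSOTf cat., CH2Cl2, −78 °C, 20 in excess). This is the established Lewis-acid interflavan condensation of a 4-alkoxyflavan-3-yl ester with a flavan nucleophile. The upper unit then derives from epicatechin instead of from 12, no new compound is made (F0), and the route is rejoined at 23.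

2. Step 2. What may go wrong: β-hydride elimination from the palladium alkoxide (oxidation of the benzylic carbinol to the ketone with reduction of 6) or slow C–O reductive elimination at the hindered alkoxide. Fallback: make the same C–O bond at carbon instead of at the arene, by two Mitsunobu inversions. From 5, PPh3/DIAD/4-nitrobenzoic acid (THF, 0 °C) gives the inverted ester (1S,2R)-1-[3,4-bis(benzyloxy)phenyl]-2-(methoxymethoxy)but-3-en-1-yl 4-nitrobenzoate F1. K2CO3 in MeOH then frees the anti alcohol (1S,2R)-1-[3,4-bis(benzyloxy)phenyl]-2-(methoxymethoxy)but-3-en-1-ol F2. A second Mitsunobu reaction with 3,5-bis(benzyloxy)phenol (PPh3, DIAD, toluene, 0 °C) inverts C1 again and rejoins the route at 7. Any leakage through the benzylic cation would give the C1 epimer, a diastereomer that chromatography should remove.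

3. Step 5. What may go wrong: lutidine-promoted β-elimination of the aryloxide or epimerisation at the α-carbon of the α-acyloxy aldehyde, or 1,2-acyl migration in diol 11 followed by cleavage of the wrong C–C bond. Fallback: mask the aldehyde as an acetal. From 10, K2OsO2(OH)4/NMO (acetone/H2O) gives 11, which is isolated and cleaved with silica-supported NaIO4 in CH2Cl2. Without storing the aldehyde, HC(OMe)3/PPTS/MeOH converts it into (1R,2S)-1-[3,4-bis(benzyloxy)phenyl]-1-[3,5-bis(benzyloxy)phenoxy]-3,3-dimethoxypropan-2-yl 3,4,5-tris(benzyloxy)benzoate F3. This acetal should survive chromatography and is used in place of 12 under the conditions of step 12: TMSOTf ionises it to the oxocarbenium ion, ring C closes to the 4-methoxyflavan (a standard C4-activated flavan electrophile), and this couples with 20, rejoining the route at 23.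

Further compounds
F0 | step 12 | none | none
F1 | step 2 | (1S,2R)-1-[3,4-bis(benzyloxy)phenyl]-2-(methoxymethoxy)but-3-en-1-yl 4-nitrobenzoate | COCO[C@H](C=C)[C@@H](OC(=O)c1ccc(cc1)[N+](=O)[O-])c1ccc(OCc2ccccc2)c(OCc2ccccc2)c1
F2 | step 2 | (1S,2R)-1-[3,4-bis(benzyloxy)phenyl]-2-(methoxymethoxy)but-3-en-1-ol | COCO[C@H](C=C)[C@@H](O)c1ccc(OCc2ccccc2)c(OCc2ccccc2)c1
F3 | step 5 | (1R,2S)-1-[3,4-bis(benzyloxy)phenyl]-1-[3,5-bis(benzyloxy)phenoxy]-3,3-dimethoxypropan-2-yl 3,4,5-tris(benzyloxy)benzoate | O=C(O[C@H](C(OC)OC)[C@H](Oc1cc(OCc2ccccc2)cc(OCc2ccccc2)c1)c1ccc(OCc2ccccc2)c(OCc2ccccc2)c1)c1cc(OCc2ccccc2)c(OCc2ccccc2)c(OCc2ccccc2)c1
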